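## The problem

Compound 33 is an ent-labd-8(17)-en-18-oic acid whose side chain beyond C11 is replaced by an arene. A trans-decalin (ring A = C1–C5 and C10, ring B = C5–C10) carries an equatorial carboxyl (C18) and an axial methyl (C19) at C4, the angular methyl C20 at C10, an exocyclic methylene (C17) at C8, and at C9, through the benzylic methylene C11, the C8′ position of a 2′-hydroxy-3′,7′-dimethyl-1′,4′-naphthoquinone. Four contiguous stereocentres must be set (C4, C5, C9, C10; two are quaternary). C5, C9 and C10 all lie on ring B and can be fixed in one ring-forming event. C4 has no directing neighbour and can only be controlled through the difference between its axial position, shielded by the syn-axial C20, and its open equatorial position. The C9–C11–C8′ link is the most crowded part of the molecule, because C11 lies between a neopentyl-type carbon and an arene carbon flanked by the C7′ methyl and the peri oxygen at C1′; it is better made early, between sp2 carbons, than late by substitution. The exocyclic alkene (migrates with acid, lost on hydrogenation or under radical conditions) and the hydroxyquinone (redox-active, open to hydrides and organometallics) will not survive rough treatment, so the alkene must follow all reductions and the quinone must travel as a 1,2,4-trimethoxynaphthalene. The enabling feature is ring B: with oxygen at C8 and C11 at the ketone level, ring B is the cyclohexene of a [4+2] between a C5=C6–C7=C8 oxy-diene and a C9=C10 enone that already carries C20 on C10 and the whole arene on C11. Because C5 and C10 are joined a second time through C1–C4, an intramolecular version closes ring A as well, and a malonate carbon at C4 is not a stereocentre until the rings exist.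

## Retrosynthesis

The last operations only unmask the quinone. The O–CH3 bonds at C1′ and C4′ of 31 are cut oxidatively (31 → 32) and the remaining vinylogous ester at C2′ hydrolytically (32 → 33). A single Lewis-acidic demethylation would be shorter but would expose the 8(17)-alkene to boron halides and HBr. The two-stage unmasking asks only that tetravalent cerium oxidise the arene faster than the alkene and that dilute hydroxide leave the decalin alone.

C8=C17 is cut next (Wittig), leading back to ketone 30, alcohol 29 and silyl ether 28. Olefination after every reduction keeps the alkene safe, and the precursor carries at C8 the oxygen that a 1-oxy-diene leaves there. The forward step must methylenate a ketone next to the substituted C9 without epimerising it; the C9 side chain is already equatorial, which helps.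

The C11–H and C19–H bonds are traced to C–O bonds in the diol acid 25 and removed together through the bis-xanthate 27. Compound 25 comes from the half-ester 24 by hydride reduction of the C11 ketone and the axial ester, and 24 from the diester 23 by hydrolysis of the equatorial ester. Here C4 becomes stereogenic: hydroxide takes the open equatorial ester, and the hydride then finds only one ester left. Decarboxylation and methylation of a C4 ester enolate would bring the methyl in from the equatorial side and give the wrong epimer. Compound 23 is simpler by one stereocentre; the forward steps must keep the β-silyloxy ketone from eliminating and must generate a neopentyl primary radical.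

After hydrogenation of C6=C7 (22 → 23), the key disconnection cuts C5–C10 and C8–C9 of 22 at once and opens both rings to the acyclic trienone 21. Closing only ring B on a preformed ring A would leave the two quaternary carbons of ring A to a separate asymmetric synthesis. Cutting C4–C5 and C9–C10 instead would need an extra oxygen at C3 as initiator. Compound 21 has no ring, no stereocentre and only E double bonds. The forward reaction must follow the ketone-endo, tether-exo mode, distinguish the enantiotopic faces of the enone under catalyst control, and spare an acid-sensitive silyl dienol ether.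

The C9–C11 bond of 21 is cut to the alkenyl iodide 10 and the aldehyde 19, joined through the carbinol 20. An aldol condensation of an aryl methyl ketone with a methyl ketone in the tether would make the same bond, but as a ketone–ketone aldol with no control of the C9=C10 geometry. With an alkenyl iodide the E geometry is fixed beforehand by carbometalation and survives the coupling. The coupling must tolerate two esters and a silyl dienol ether, and the oxidation of 20 must be neutral.

The diene of 10 is traced to the enal 9 (γ-deprotonation at C5 after O-silylation), the enal to the allyl group of 7 (C6=C7 by cross-metathesis with 8), and 7 to the C3–C4 bond between the allylmalonate 5 and the diiodide 4. Forming the enol ether before the ketone exists avoids enolising an enal beside an enolisable aryl enone. Compound 4 comes from the iodo alcohol 3, and 3 from pent-4-yn-1-ol 1 by methylalumination and iodination, the step that defines the later C9=C10 geometry.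

The aldehyde 19 is taken back through the bromide 17 (formyl for bromine via the aryllithium 18), the hydroxyquinone 15 (reductive methylation via the triol 16), the epoxide 14 and the bromoquinone 13 to the bromide 12 and the hydrocarbon 11. Bromine is introduced first, where substitution of 11 is unambiguous (α and ortho to methyl). This avoids a late substitution of the fully oxygenated naphthalene, but it asks the CrO3 oxidation of 12 to choose the bromine-free ring.

## Roads not taken

Alternative 1: The cut is the single bond C8–C9 of ring B on a finished ring A. Forward, Bu3SnH and an initiator turn the C9 xanthate A2 into a secondary radical that closes 6-exo-dig onto the internal carbon of a terminal alkyne; reduction of the vinyl radical gives the bis-silyl ether A1 with the 8(17)-methylene in place.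
- Merits: the exocyclic alkene comes out of the ring closure, so steps 15, 20, 21 and 22 of the chosen route have no counterpart; there is no C11 oxygen to remove; the conditions are neutral.
- Weak points: the step makes one ring and one stereocentre. C4, C5 and C10 (two quaternary, adjacent) must already be in A2, and making such a cyclohexane as one enantiomer is a problem of about the size of the one being solved. The C9 configuration would rest on the conformational preference of a radical next to a quaternary carbon, and 6-exo-dig closure competes with direct reduction. A1 also stops at C12, so the whole naphthoquinone, including the crowded C11–C8′ link, is still to be built and C18 still to be oxidised.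
- Comparison: Alternative 1 handles the methylene group better. The chosen plan sets against this the formation of both rings and of C5, C9 and C10 in one step from an achiral chain, and the arrival of the complete arene before the cyclisation.

Alternative 2: The cut removes C3′ from the quinone ring (bonds C3′–C4′ and C3′–C2′), tracing the naphthalene to an indanone. Forward, a methyl-bearing chlorocarbene from a diazirine cyclopropanates the silyl enol ether A4; the chlorocyclopropane opens with loss of chloride and silyl, and the five-membered ring becomes the 2-methyl-1-naphthol ring of A3.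
- Merits: the C3′ methyl and C4′ oxygen are placed without regiochemical doubt; halocarbene ring expansion of indenyl ethers is a known reaction type; the decalin stereocentres are finished and the C8 ketone is protected.
- Weak points: it is a step on the periphery. It does not say how the four decalin stereocentres or the hindered C9–C11–arene link in A4 are made. It leaves the C1′ and C2′ oxygens to later oxidation and hydroxylation on a valuable intermediate, and it needs a hazardous carbene precursor.
- Comparison: in certainty of arene regiochemistry it is at least the equal of the chosen plan, which depends on the ring selectivity of step 7. The chosen plan sets against this six arene steps on cheap material before the fragments meet, and a key step spent on the stereochemical core.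

Alternative 3: The cut takes C4–C5 and C9–C10, the two bonds of a cation–olefin bicyclisation. Forward, MeAlCl2 opens the (3R)-epoxide of the acyclic epoxy-diene A6 at C4, C5 attacks C4, C9 attacks C10, and the allylsilane ends the cascade by losing silicon, so both rings and the 8(17)-methylene of A5 arise together.
- Merits, in two respects better than the chosen plan: the absolute configuration comes from an asymmetric epoxidation, a more secure source than an untested catalytic cycloaddition; and C4 emerges with its methyl and its oxygenated carbon already different, so nothing like steps 16–19 is needed. The exocyclic alkene is also formed directly.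
- Weak points: the C3 hydroxyl of A5 is absent from the target and must be removed radically beside the new alkene. Epoxide-initiated bicyclisations are moderately efficient, and here the electron-withdrawing silyloxymethyl group sits on the carbon that must carry the positive charge. The electron-rich trimethoxynaphthalene in A6 can bind the Lewis acid or intercept a cation. A6 needs two stereodefined trisubstituted alkenes (one an allylsilane) and an enantioselective epoxidation of a third.
- Comparison: against the better absolute control, the chosen plan sets a concerted ring construction whose relative configuration follows from alkene geometry, a precursor assembled by malonate alkylation, no superfluous oxygen at C3, and C18 at the acid level from the start.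

Key step: step 14

Remarks before the steps (conventions and assumptions):
- Labdane numbering is used for the decalin and primed locants for the naphthalene (C8′ is bonded to C11); α is the face of the decalin that carries C20, β the opposite face.
- Dimethyl 2-allylmalonate 5 is taken as a commercial material.
- The carbinol centre C11 in 20 and in 25–27 is formed without control and is removed again, so it is drawn without a descriptor; the epoxide 14 is racemic.
- The sense of induction in step 14 is to be established on the first run.

## Route

Step 1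
Reactants: 1 pent-4-yn-1-ol
Product: 3 (4E)-5-iodo-4-methylpent-4-en-1-ol, via alkenylalane 2 (not isolated)
Conditions: AlMe3 (3 equiv), Cp2ZrCl2 (0.25 equiv), CH2Cl2, 0 °C → rt; then I2, THF, −30 → 0 °C; aq. K2CO3
Reagents that add atoms: trimethylaluminium, C[Al](C)C; iodine, [I][I]
Why: Zirconium-catalysed carboalumination of the terminal alkyne (Negishi) adds methyl and aluminium syn, with methyl on the internal carbon; iodinolysis of the alkenyl–Al bond goes with retention, fixing the E geometry that becomes the C9=C10 enone geometry.

Step 2
Reactants: 3 (4E)-5-iodo-4-methylpent-4-en-1-ol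
Product: 4 (1E)-1,5-diiodo-2-methylpent-1-ene
Conditions: PPh3, I2, imidazole, CH2Cl2, 0 °C → rt
Reagents that add atoms: iodine, [I][I]
Why: Appel iodination of the primary alcohol (SN2 on the alkoxyphosphonium ion); the alkenyl iodide is inert.

Step 3
Reactants: 5 dimethyl 2-allylmalonate; 4 (1E)-1,5-diiodo-2-methylpent-1-ene
Product: 7 dimethyl 2-allyl-2-[(4E)-5-iodo-4-methylpent-4-en-1-yl]malonate, via sodium enolate 6 (not isolated)
Conditions: NaH, THF/DMF, 0 °C; then 4, rt
Reagents that add atoms: none
Why: Malonate alkylation: the enolate displaces the primary iodide by SN2 and creates the quaternary, non-stereogenic C4; the sp2 C–I bond does not react.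

Step 4
Reactants: 7 dimethyl 2-allyl-2-[(4E)-5-iodo-4-methylpent-4-en-1-yl]malonate; 8 (2E)-but-2-enal
Product: 9 dimethyl 2-[(4E)-5-iodo-4-methylpent-4-en-1-yl]-2-[(2E)-4-oxobut-2-en-1-yl]malonate
Conditions: 8 (5 equiv), second-generation Hoveyda–Grubbs catalyst (5 mol %), CH2Cl2, 40 °C
Reagents that add atoms: none
Why: Olefin cross-metathesis of a terminal alkene with an electron-poor partner gives the E-enal; the trisubstituted alkenyl iodide is too hindered to enter the catalytic cycle.

Step 5
Reactants: 9 dimethyl 2-[(4E)-5-iodo-4-methylpent-4-en-1-yl]-2-[(2E)-4-oxobut-2-en-1-yl]malonate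
Product: 10 dimethyl 2-[(4E)-5-iodo-4-methylpent-4-en-1-yl]-2-[(1E,3E)-4-(triisopropylsilyloxy)buta-1,3-dien-1-yl]malonate
Conditions: TIPSOTf, Et3N, CH2Cl2, −78 → 0 °C
Reagents that add atoms: triisopropylsilyl trifluoromethanesulfonate, CC(C)[Si](OS(=O)(=O)C(F)(F)F)(C(C)C)C(C)C
Why: Soft enolisation: O-silylation of the enal and loss of a γ-proton from C5 give the 1-silyloxydiene; the s-trans enal leads to the E enol ether and the quaternary C4 forces the new C5=C6 bond to be E. C8 later becomes a ketone, so a minor enol ether isomer would cost rate in step 14 but not the configuration of the target.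

Step 6
Reactants: 11 2,6-dimethylnaphthalene
Product: 12 1-bromo-2,6-dimethylnaphthalene
Conditions: NBS (1.0 equiv), MeCN, 0 °C → rt
Reagents that add atoms: N-bromosuccinimide, O=C1CCC(=O)N1Br
Why: Electrophilic aromatic bromination goes to the α-position ortho to a methyl group, as known for 2-methylnaphthalenes; one equivalent avoids the 1,5-dibromide.

Step 7
Reactants: 12 1-bromo-2,6-dimethylnaphthalene
Product: 13 5-bromo-2,6-dimethylnaphthalene-1,4-dione
Conditions: CrO3, AcOH/H2O, 60 °C
Reagents that add atoms: chromium trioxide, O=[Cr](=O)=O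
Why: Chromic acid oxidation of a naphthalene to the 1,4-quinone takes the more electron-rich ring, here the methyl-bearing ring without bromine, whose two α-positions are free; the brominated ring cannot give a para-quinone without losing bromine. The halogen ends up peri to the carbonyl that will neighbour the hydroxyl.

Step 8
Reactants: 13 5-bromo-2,6-dimethylnaphthalene-1,4-dione
Product: 14 6-bromo-1a,5-dimethyl-1a,7a-dihydronaphtho[2,3-b]oxirene-2,7-dione
Conditions: 30% H2O2, Na2CO3, EtOH/H2O, 0 °C → rt
Reagents that add atoms: hydrogen peroxide, OO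
Why: Weitz–Scheffer nucleophilic epoxidation of the electron-poor quinone C=C bond by hydroperoxide anion.

Step 9
Reactants: 14 6-bromo-1a,5-dimethyl-1a,7a-dihydronaphtho[2,3-b]oxirene-2,7-dione
Product: 15 5-bromo-3-hydroxy-2,6-dimethylnaphthalene-1,4-dione
Conditions: conc. H2SO4, rt; then ice/H2O
Reagents that add atoms: none
Why: Acid-induced isomerisation of the epoxy-dione: ring opening and enolisation leave the hydroxyl on the carbon that carried hydrogen, the classical route from 2-methylnaphthoquinone oxides to 2-hydroxy-3-methylnaphthoquinones.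

Step 10
Reactants: 15 5-bromo-3-hydroxy-2,6-dimethylnaphthalene-1,4-dione
Product: 17 5-bromo-1,3,4-trimethoxy-2,6-dimethylnaphthalene, via naphthalenetriol 16 (not isolated)
Conditions: Na2S2O4, THF/H2O; then KOH, Me2SO4, Bu4NBr, rt, N2
Reagents that add atoms: dimethyl sulfate, COS(=O)(=O)OC
Why: Reductive methylation: dithionite reduces the hydroxyquinone to the triol, which is O-methylated three times (Williamson, phase transfer) before it can reoxidise.

Step 11
Reactants: 17 5-bromo-1,3,4-trimethoxy-2,6-dimethylnaphthalene
Product: 19 5,7,8-trimethoxy-2,6-dimethylnaphthalene-1-carbaldehyde, via aryllithium 18 (not isolated)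
Conditions: n-BuLi, THF, −78 °C; then DMF, −78 °C → rt; 1 M HCl
Reagents that add atoms: N,N-dimethylformamide, CN(C)C=O
Why: Bromine–lithium exchange followed by formylation of the aryllithium with DMF; exchange is faster than any deprotonation and puts the formyl group at the position defined in step 6.

Step 12
Reactants: 10 dimethyl 2-[(4E)-5-iodo-4-methylpent-4-en-1-yl]-2-[(1E,3E)-4-(triisopropylsilyloxy)buta-1,3-dien-1-yl]malonate; 19 5,7,8-trimethoxy-2,6-dimethylnaphthalene-1-carbaldehyde
Product: 20 dimethyl 2-[(4E)-6-hydroxy-4-methyl-6-(5,7,8-trimethoxy-2,6-dimethylnaphthalen-1-yl)hex-4-en-1-yl]-2-[(1E,3E)-4-(triisopropylsilyloxy)buta-1,3-dien-1-yl]malonate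
Conditions: CrCl2 (5 equiv), NiCl2 (2 mol %), DMF/THF, rt
Reagents that add atoms: none
Why: Nozaki–Hiyama–Kishi coupling: zerovalent nickel inserts into the alkenyl C–I bond with retention, the alkenyl group passes to trivalent chromium and adds only to the aldehyde, leaving esters and the silyl enol ether untouched. The C9–C11 bond is made between sp2 carbons before the site becomes neopentyl; the carbinol configuration is irrelevant.

Step 13
Reactants: 20 dimethyl 2-[(4E)-6-hydroxy-4-methyl-6-(5,7,8-trimethoxy-2,6-dimethylnaphthalen-1-yl)hex-4-en-1-yl]-2-[(1E,3E)-4-(triisopropylsilyloxy)buta-1,3-dien-1-yl]malonate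
Product: 21 dimethyl 2-[(4E)-4-methyl-6-oxo-6-(5,7,8-trimethoxy-2,6-dimethylnaphthalen-1-yl)hex-4-en-1-yl]-2-[(1E,3E)-4-(triisopropylsilyloxy)buta-1,3-dien-1-yl]malonate
Conditions: MnO2 (excess), CH2Cl2, rt; product kept cold and used at once
Reagents that add atoms: none
Why: MnO2 oxidation of an allylic and benzylic alcohol to the enone; it is neutral and heterogeneous and should leave the silyl dienol ether and the E alkene intact.

Step 14
Reactants: 21 dimethyl 2-[(4E)-4-methyl-6-oxo-6-(5,7,8-trimethoxy-2,6-dimethylnaphthalen-1-yl)hex-4-en-1-yl]-2-[(1E,3E)-4-(triisopropylsilyloxy)buta-1,3-dien-1-yl]malonate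
Product: 22 dimethyl (4aR,5S,6R,8aS)-4a-methyl-5-(5,7,8-trimethoxy-2,6-dimethylnaphthalene-1-carbonyl)-6-(triisopropylsilyloxy)-3,4,4a,5,6,8a-hexahydronaphthalene-1,1(2H)-dicarboxylate
Conditions: 3,3-diphenyl-1-(2-methylphenyl)tetrahydro-1H,3H-pyrrolo[1,2-c][1,3,2]oxazaborole (20 mol %; enantiomer chosen for the configuration of 22), Tf2NH (18 mol %), CH2Cl2, −78 → −40 °C
Reagents that add atoms: none
Why: Proposed new method: enantiofacial control of an intramolecular Diels–Alder reaction of a β,β-disubstituted aryl enone by a cationic oxazaborolidine has not been shown; the closest known reaction types are oxazaborolidinium-catalysed enantioselective Diels–Alder additions of silyloxydienes to acyclic enones, the same catalysis of intramolecular cycloadditions of trienals, and achiral Lewis-acid-promoted cyclisations of 1,7,9-decatrien-3-ones to trans-decalins. The boron cation binds the ketone oxygen of 21, lowers the enone LUMO and triggers a concerted, asynchronous [4+2] in which C5–C10 (diene terminus to enone β-carbon) leads and C8–C9 follows. Ring B closes as the cyclohexene of the cycloaddition, and ring A closes in the same event as a six-membered carbocycle because the four-carbon tether C1–C4 links the two termini C10 and C5 (fused mode). The trans relation of H5 and C20 follows from the transition state with the activated ketone endo and the tether exo; C9 is tied to C10 by the E geometry of the enone (C11 cis to C20) and C8 to C5 by the E,E geometry of the diene, both by suprafacial addition. The absolute configuration is left to the catalyst: in the α-C–H···O binding mode the chosen enantiomer covers the Si face of C9 with a phenyl group, so the diene should add to the Re face, as 22 requires. The step needs endo (trans-fused) over exo (cis-fused) selectivity, which the terminal carbonyl, the E enone and Lewis acid activation secure, and it needs the cycloaddition to outrun protodesilylation, for which the robust TIPS enol ether and low temperature are chosen. The gem-diester favours the folded conformer (Thorpe–Ingold effect) and keeps C4 free of any stereochemical question.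

Step 15
Reactants: 22 trans-fused Diels–Alder adduct (6-ene)
Product: 23 dimethyl (4aR,5S,6R,8aS)-4a-methyl-5-(5,7,8-trimethoxy-2,6-dimethylnaphthalene-1-carbonyl)-6-(triisopropylsilyloxy)octahydronaphthalene-1,1(2H)-dicarboxylate
Conditions: H2 (1 atm), Pd/C (10%), EtOAc, rt
Reagents that add atoms: none
Why: Heterogeneous hydrogenation of the only alkene, a cis-disubstituted ring alkene; the twisted aryl ketone and the naphthalene are not reduced at 1 atm.

Step 16
Reactants: 23 saturated diester ketone
Product: 24 half-ester of 23 with the equatorial C4 ester (C18) as CO2H and the axial one (C19) as CO2Me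
Conditions: LiOH·H2O (3 equiv), THF/MeOH/H2O, 0 °C → rt; 1 M HCl to pH 3
Reagents that add atoms: lithium hydroxide, [Li+].[OH-]
Why: Saponification (BAc2) discriminates the esters sterically: the axial ester is shielded by the syn-axial C20, so hydroxide takes the equatorial one, which becomes C18; this sets C4. The C9–H is hindered and its enolate strained, which should hold back β-elimination of the silyloxy group.

Step 17
Reactants: 24 half-ester (18-acid, 19-methyl ester)
Product: 25 diol acid with C11 as CH(OH) and the axial C4 group as CH2OH and C18 as CO2H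
Conditions: LiEt3BH (6 equiv), THF, 0 → 40 °C; 1 M HCl
Reagents that add atoms: none
Why: The borohydride first turns the acid into a carboxylate that it cannot reduce, then reduces the C11 ketone and the axial ester to alcohols; ester over carboxylate is the known chemoselectivity of this hydride.

Step 18
Reactants: 25 11,19-diol 18-acid
Product: 27 11,19-bis(S-methyl dithiocarbonate) of 25 with free C18 acid, via trisodium bis(dithiocarbonate) 26 (not isolated)
Conditions: NaH (5 equiv), imidazole (cat.), THF, 0 °C → rt; CS2; then MeI (2.3 equiv), 0 °C; 1 M HCl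
Reagents that add atoms: carbon disulfide, S=C=S; iodomethane, CI
Why: Xanthate formation: both alkoxides add to CS2 and the dithiocarbonate anions are S-methylated far faster than the hindered sodium carboxylate is O-methylated in THF. The TIPS group is slow to migrate to the neighbouring C11 alkoxide.

Step 19
Reactants: 27 11,19-bis(S-methyl dithiocarbonate)
Product: 28 8-(triisopropylsilyloxy)-11-(5,7,8-trimethoxy-2,6-dimethylnaphthalen-1-yl)-12,13,14,15,16,17-hexanor-ent-labdan-18-oic acid
Conditions: Bu3SnH (6 equiv), AIBN (portionwise), toluene, 110 °C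
Reagents that add atoms: none
Why: Barton–McCombie deoxygenation at both carbons in one radical chain: the stannyl radical adds to C=S, β-scission gives the benzylic C11 radical and the primary C19 radical, and each is reduced by the tin hydride. No stereocentre is touched; the axial C19 methyl is now in place.

Step 20
Reactants: 28 C8 silyl ether acid
Product: 29 8-hydroxy-11-(5,7,8-trimethoxy-2,6-dimethylnaphthalen-1-yl)-12,13,14,15,16,17-hexanor-ent-labdan-18-oic acid
Conditions: TBAF (5 equiv), THF, 50 °C; 1 M HCl
Reagents that add atoms: none
Why: Fluoride cleavage of the silyl ether, driven by Si–F bond formation; nothing else in 28 responds to fluoride.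

Step 21
Reactants: 29 C8 alcohol acid
Product: 30 8-oxo-11-(5,7,8-trimethoxy-2,6-dimethylnaphthalen-1-yl)-12,13,14,15,16,17-hexanor-ent-labdan-18-oic acid
Conditions: Dess–Martin periodinane, NaHCO3, CH2Cl2, rt
Reagents that add atoms: none
Why: Dess–Martin oxidation of the secondary alcohol to the C8 ketone; the C9 side chain is already in the more stable equatorial position, so enolisation cannot change it.

Step 22
Reactants: 30 C8 ketone acid
Product: 31 11-(5,7,8-trimethoxy-2,6-dimethylnaphthalen-1-yl)-12,13,14,15,16-pentanor-ent-labd-8(17)-en-18-oic acid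
Conditions: Ph3PCH3Br (6 equiv), KOtBu (5.5 equiv), toluene, 80 °C; 1 M HCl
Reagents that add atoms: methyltriphenylphosphonium bromide, C[P+](c1ccccc1)(c1ccccc1)c1ccccc1.[Br-]
Why: Wittig methylenation; excess ylide first forms the carboxylate and then converts the ketone into the exocyclic alkene, as known for 8-oxo decalins carrying a C9 arylmethyl group.

Step 23
Reactants: 31 trimethoxynaphthalene alkene acid
Product: 32 11-(7-methoxy-2,6-dimethyl-5,8-dioxo-5,8-dihydronaphthalen-1-yl)-12,13,14,15,16-pentanor-ent-labd-8(17)-en-18-oic acid
Conditions: (NH4)2Ce(NO3)6 (2.5 equiv), MeCN/H2O, 0 °C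
Reagents that add atoms: water, O
Why: Oxidative demethylation of the 1′,4′-dimethoxy unit by single-electron oxidation with tetravalent cerium gives the para-quinone and keeps the C2′ methoxy group; the arene is oxidised far faster than the 1,1-disubstituted alkene. An ortho-quinone isomer, if formed, would give the same product in step 24.

Step 24
Reactants: 32 methoxyquinone acid
Product: 33 (1S,4aS,5R,8aS)-5-[(7-hydroxy-2,6-dimethyl-5,8-dioxo-5,8-dihydronaphthalen-1-yl)methyl]-1,4a-dimethyl-6-methylidenedecahydronaphthalene-1-carboxylic acid
Conditions: 1 M NaOH, THF/MeOH, rt, Ar; then 1 M HCl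
Reagents that add atoms: sodium hydroxide, [Na+].[OH-]
Why: Addition–elimination of hydroxide at C2′ of the vinylogous ester gives the hydroxyquinone anion; acidification liberates 33 with all four stereocentres untouched.

## Compound list

1 | pent-4-yn-1-ol | C#CCCCO | starting material
2 | dimethyl{(1E)-5-[(dimethylalumanyl)oxy]-2-methylpent-1-en-1-yl}alumane | C[Al](C)OCCC/C(C)=C/[Al](C)C | intermediate (not isolated)
3 | (4E)-5-iodo-4-methylpent-4-en-1-ol | OCCC/C(C)=C/I | intermediate
4 | (1E)-1,5-diiodo-2-methylpent-1-ene | ICCC/C(C)=C/I | intermediate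
5 | dimethyl 2-allylmalonate (dimethyl 2-(prop-2-en-1-yl)propanedioate) | C=CCC(C(=O)OC)C(=O)OC | starting material
6 | sodium enolate of 5 | [Na+].C=CC[C-](C(=O)OC)C(=O)OC | intermediate (not isolated)
7 | dimethyl 2-allyl-2-[(4E)-5-iodo-4-methylpent-4-en-1-yl]malonate | C=CCC(CCC/C(C)=C/I)(C(=O)OC)C(=O)OC | intermediate
8 | (2E)-but-2-enal | C/C=C/C=O | starting material
9 | dimethyl 2-[(4E)-5-iodo-4-methylpent-4-en-1-yl]-2-[(2E)-4-oxobut-2-en-1-yl]malonate | O=C/C=C/CC(CCC/C(C)=C/I)(C(=O)OC)C(=O)OC | intermediate
10 | dimethyl 2-[(4E)-5-iodo-4-methylpent-4-en-1-yl]-2-[(1E,3E)-4-(triisopropylsilyloxy)buta-1,3-dien-1-yl]malonate | CC(C)[Si](C(C)C)(C(C)C)O/C=C/C=C/C(CCC/C(C)=C/I)(C(=O)OC)C(=O)OC | intermediate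
11 | 2,6-dimethylnaphthalene | Cc1ccc2cc(C)ccc2c1 | starting material
12 | 1-bromo-2,6-dimethylnaphthalene | Cc1ccc2c(Br)c(C)ccc2c1 | intermediate
13 | 5-bromo-2,6-dimethylnaphthalene-1,4-dione | CC1=CC(=O)c2c(Br)c(C)ccc2C1=O | intermediate
14 | 6-bromo-1a,5-dimethyl-1a,7a-dihydronaphtho[2,3-b]oxirene-2,7-dione (2,3-epoxide of 13; racemic, oxirane cis-fused) | CC12OC1C(=O)c1c(Br)c(C)ccc1C2=O | intermediate
15 | 5-bromo-3-hydroxy-2,6-dimethylnaphthalene-1,4-dione | CC1=C(O)C(=O)c2c(Br)c(C)ccc2C1=O | intermediate
16 | 8-bromo-3,7-dimethylnaphthalene-1,2,4-triol | Cc1c(O)c(O)c2c(Br)c(C)ccc2c1O | intermediate (not isolated)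
17 | 5-bromo-1,3,4-trimethoxy-2,6-dimethylnaphthalene | COc1c(C)c(OC)c(OC)c2c(Br)c(C)ccc12 | intermediate
18 | (5,7,8-trimethoxy-2,6-dimethylnaphthalen-1-yl)lithium | [Li]c1c(C)ccc2c(OC)c(C)c(OC)c(OC)c12 | intermediate (not isolated)
19 | 5,7,8-trimethoxy-2,6-dimethylnaphthalene-1-carbaldehyde | O=Cc1c(C)ccc2c(OC)c(C)c(OC)c(OC)c12 | intermediate
20 | dimethyl 2-[(4E)-6-hydroxy-4-methyl-6-(5,7,8-trimethoxy-2,6-dimethylnaphthalen-1-yl)hex-4-en-1-yl]-2-[(1E,3E)-4-(triisopropylsilyloxy)buta-1,3-dien-1-yl]malonate (racemic at the carbinol carbon) | CC(C)[Si](C(C)C)(C(C)C)O/C=C/C=C/C(CCC/C(C)=C/C(O)c1c(C)ccc2c(OC)c(C)c(OC)c(OC)c12)(C(=O)OC)C(=O)OC | intermediate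
21 | dimethyl 2-[(4E)-4-methyl-6-oxo-6-(5,7,8-trimethoxy-2,6-dimethylnaphthalen-1-yl)hex-4-en-1-yl]-2-[(1E,3E)-4-(triisopropylsilyloxy)buta-1,3-dien-1-yl]malonate | CC(C)[Si](C(C)C)(C(C)C)O/C=C/C=C/C(CCC/C(C)=C/C(=O)c1c(C)ccc2c(OC)c(C)c(OC)c(OC)c12)(C(=O)OC)C(=O)OC | intermediate
22 | dimethyl (4aR,5S,6R,8aS)-4a-methyl-5-(5,7,8-trimethoxy-2,6-dimethylnaphthalene-1-carbonyl)-6-(triisopropylsilyloxy)-3,4,4a,5,6,8a-hexahydronaphthalene-1,1(2H)-dicarboxylate (trans-fused; H5 β; C20, the C9 aroyl group and O8 α; 6-ene) | CC(C)[Si](C(C)C)(C(C)C)O[C@@H]1C=C[C@H]2[C@@](C)(CCCC2(C(=O)OC)C(=O)OC)[C@@H]1C(=O)c1c(C)ccc2c(OC)c(C)c(OC)c(OC)c12 | intermediate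
23 | dimethyl (4aR,5S,6R,8aS)-4a-methyl-5-(5,7,8-trimethoxy-2,6-dimethylnaphthalene-1-carbonyl)-6-(triisopropylsilyloxy)octahydronaphthalene-1,1(2H)-dicarboxylate (6,7-dihydro-22) | CC(C)[Si](C(C)C)(C(C)C)O[C@@H]1CC[C@H]2[C@@](C)(CCCC2(C(=O)OC)C(=O)OC)[C@@H]1C(=O)c1c(C)ccc2c(OC)c(C)c(OC)c(OC)c12 | intermediate
24 | half-ester of 23: equatorial C4 carboxyl (C18, β, trans to C20) as CO2H, axial C4 carboxyl (C19, α) as CO2Me; other centres as in 23 | CC(C)[Si](C(C)C)(C(C)C)O[C@@H]1CC[C@H]2[C@@](C)(CCC[C@]2(C(=O)OC)C(=O)O)[C@@H]1C(=O)c1c(C)ccc2c(OC)c(C)c(OC)c(OC)c12 | intermediate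
25 | diol acid: 24 with C11 as CH(OH) (configuration open) and the axial C4 substituent as CH2OH; C18 as CO2H | CC(C)[Si](C(C)C)(C(C)C)O[C@@H]1CC[C@H]2[C@@](C)(CCC[C@]2(CO)C(=O)O)[C@@H]1C(O)c1c(C)ccc2c(OC)c(C)c(OC)c(OC)c12 | intermediate
26 | trisodium salt of 25 as carboxylate and 11,19-bis(dithiocarbonate) | [Na+].[Na+].[Na+].CC(C)[Si](C(C)C)(C(C)C)O[C@@H]1CC[C@H]2[C@@](C)(CCC[C@]2(COC(=S)[S-])C(=O)[O-])[C@@H]1C(OC(=S)[S-])c1c(C)ccc2c(OC)c(C)c(OC)c(OC)c12 | intermediate (not isolated)
27 | 11,19-bis(S-methyl dithiocarbonate) of 25, free C18 acid | CC(C)[Si](C(C)C)(C(C)C)O[C@@H]1CC[C@H]2[C@@](C)(CCC[C@]2(COC(=S)SC)C(=O)O)[C@@H]1C(OC(=S)SC)c1c(C)ccc2c(OC)c(C)c(OC)c(OC)c12 | intermediate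
28 | 8-(triisopropylsilyloxy)-11-(5,7,8-trimethoxy-2,6-dimethylnaphthalen-1-yl)-12,13,14,15,16,17-hexanor-ent-labdan-18-oic acid (O8 axial, cis to C20; C19 methyl axial) | CC(C)[Si](C(C)C)(C(C)C)O[C@@H]1CC[C@H]2[C@@](C)(CCC[C@]2(C)C(=O)O)[C@@H]1Cc1c(C)ccc2c(OC)c(C)c(OC)c(OC)c12 | intermediate
29 | 8-hydroxy-11-(5,7,8-trimethoxy-2,6-dimethylnaphthalen-1-yl)-12,13,14,15,16,17-hexanor-ent-labdan-18-oic acid (OH cis to C20) | O[C@@H]1CC[C@H]2[C@@](C)(CCC[C@]2(C)C(=O)O)[C@@H]1Cc1c(C)ccc2c(OC)c(C)c(OC)c(OC)c12 | intermediate
30 | 8-oxo-11-(5,7,8-trimethoxy-2,6-dimethylnaphthalen-1-yl)-12,13,14,15,16,17-hexanor-ent-labdan-18-oic acid | O=C1CC[C@H]2[C@@](C)(CCC[C@]2(C)C(=O)O)[C@@H]1Cc1c(C)ccc2c(OC)c(C)c(OC)c(OC)c12 | intermediate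
31 | 11-(5,7,8-trimethoxy-2,6-dimethylnaphthalen-1-yl)-12,13,14,15,16-pentanor-ent-labd-8(17)-en-18-oic acid | C=C1CC[C@H]2[C@@](C)(CCC[C@]2(C)C(=O)O)[C@@H]1Cc1c(C)ccc2c(OC)c(C)c(OC)c(OC)c12 | intermediate
32 | 11-(7-methoxy-2,6-dimethyl-5,8-dioxo-5,8-dihydronaphthalen-1-yl)-12,13,14,15,16-pentanor-ent-labd-8(17)-en-18-oic acid | C=C1CC[C@H]2[C@@](C)(CCC[C@]2(C)C(=O)O)[C@@H]1Cc1c(C)ccc2c1C(=O)C(OC)=C(C)C2=O | intermediate
33 | CNP0259461.3: (1S,4aS,5R,8aS)-5-[(7-hydroxy-2,6-dimethyl-5,8-dioxo-5,8-dihydronaphthalen-1-yl)methyl]-1,4a-dimethyl-6-methylidenedecahydronaphthalene-1-carboxylic acid (labdane numbering 4S,5S,9R,10S) | C=C1CC[C@H]2[C@@](C)(CCC[C@]2(C)C(=O)O)[C@@H]1Cc1c(C)ccc2c1C(=O)C(O)=C(C)C2=O | target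

## Step count and least certain steps

Total: 24 steps. Longest linear sequence: 19 steps (11 → 33 through steps 6–24); the other branch (1 → 33 through steps 1–5 and 12–24) has 18.

Step 14 (key step, carries the label).
- What may go wrong: weak facial discrimination. The catalyst must bind a ketone whose one lone pair is screened by the cis β-methyl group of the s-cis enone and the other by the 2,6-disubstituted arene, so the usual binding mode may not be reached. Three further processes threaten it: protonation and loss of the silyl dienol ether by the strong acid, a stepwise Mukaiyama–Michael pathway that relaxes the endo control, and an uncatalysed background cycloaddition of 21 that lowers the enantiomeric purity.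
- Fallback (known chemistry): 21 is cyclised with the achiral Lewis acid Me2AlCl (CH2Cl2, −78 → −20 °C), the established way to trans-fused adducts of 1,7,9-decatrien-3-ones. This gives 22 as a racemate, that is together with its enantiomer ent-22 F1. Hydrogenation and selective saponification as in steps 15 and 16 carry the racemate through ent-23 F2 to the half-acids 24 and ent-24 F3. The acid is resolved by crystallisation of the 1-phenylethylammonium salt of 24 F4 (the amine is used as whichever enantiomer makes this salt the less soluble one). Acidification returns 24, and the route continues at step 17.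

Step 12.
- What may go wrong: slow addition of the alkenylchromium species to the doubly ortho-substituted aldehyde, during which the Lewis-acidic chromium salts and traces of water hydrolyse the silyl dienol ether; the freed enal then competes as electrophile.
- Fallback: the coupling is run before the diene exists. From 7, coupling with 19 under the same CrCl2/NiCl2 conditions gives the allyl-malonate carbinol F5, MnO2 gives the allyl-malonate aryl enone F6, and cross-metathesis with 8 gives the enal aryl enone F7 (the trisubstituted enone is inert to metathesis). Enolisation with TIPSOTf/Et3N at −78 °C, where the aldehyde should be silylated faster than the shielded aryl ketone, returns to 21.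

Step 16.
- What may go wrong: β-elimination of the silyloxy group through the C9 enolate (C9–H and C8–O are trans-diaxial) while the neopentyl-type ester hydrolyses slowly; incomplete discrimination between the two esters is the second concern.
- Fallback: the ketone is removed before any base is applied. From 23, SmI2 in THF/MeOH (the known single-electron reduction of β-silyloxy ketones, indifferent to esters and to steric shielding) gives the C11 alcohol of 23 F8. Hydroxide then opens the equatorial ester without risk of elimination to give the hydroxy half-acid F9, and LiEt3BH reduces only the axial ester, returning to 25.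

Step 19.
- What may go wrong: slow β-scission of the adduct radical of the primary neopentyl xanthate, so that it is reduced before it fragments and the alcohol is returned; the benzylic xanthate may undergo thermal syn-elimination at the temperature the primary one needs.
- Fallback: the primary carbon is deoxygenated through a halide. From 25, esterification with TMSCHN2 gives the methyl ester of 25 F10. The Appel reaction (PPh3, I2, imidazole, toluene, 80 °C) converts only the primary alcohol into the C19 iodide F11, since the hindered benzylic alcohol does not react. Xanthate formation at C11 gives the iodide xanthate F12, and one Bu3SnH reduction removes iodine and xanthate to give the methyl ester of 28 F13. SN2 demethylation with LiSPr in HMPA, which does not need access to the hindered carbonyl group, returns to 28.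

## Further compounds

F1 | step 14 | ent-22, enantiomer of the adduct 22, formed with it in the racemic cyclisation | CC(C)[Si](C(C)C)(C(C)C)O[C@H]1C=C[C@@H]2[C@](C)(CCCC2(C(=O)OC)C(=O)OC)[C@H]1C(=O)c1c(C)ccc2c(OC)c(C)c(OC)c(OC)c12
F2 | step 14 | ent-23, enantiomer of the saturated diester 23 | CC(C)[Si](C(C)C)(C(C)C)O[C@H]1CC[C@@H]2[C@](C)(CCCC2(C(=O)OC)C(=O)OC)[C@H]1C(=O)c1c(C)ccc2c(OC)c(C)c(OC)c(OC)c12
F3 | step 14 | ent-24, enantiomer of the half-ester 24 | CC(C)[Si](C(C)C)(C(C)C)O[C@H]1CC[C@@H]2[C@](C)(CCC[C@@]2(C(=O)OC)C(=O)O)[C@H]1C(=O)c1c(C)ccc2c(OC)c(C)c(OC)c(OC)c12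
F4 | step 14 | 1-phenylethylammonium salt of 24 (the structure does not show the hand of the amine) | CC(C)[Si](C(C)C)(C(C)C)O[C@@H]1CC[C@H]2[C@@](C)(CCC[C@]2(C(=O)OC)C(=O)[O-])[C@@H]1C(=O)c1c(C)ccc2c(OC)c(C)c(OC)c(OC)c12.CC([NH3+])c1ccccc1
F5 | step 12 | dimethyl 2-allyl-2-[(4E)-6-hydroxy-4-methyl-6-(5,7,8-trimethoxy-2,6-dimethylnaphthalen-1-yl)hex-4-en-1-yl]malonate (racemic carbinol) | C=CCC(CCC/C(C)=C/C(O)c1c(C)ccc2c(OC)c(C)c(OC)c(OC)c12)(C(=O)OC)C(=O)OC
F6 | step 12 | dimethyl 2-allyl-2-[(4E)-4-methyl-6-oxo-6-(5,7,8-trimethoxy-2,6-dimethylnaphthalen-1-yl)hex-4-en-1-yl]malonate | C=CCC(CCC/C(C)=C/C(=O)c1c(C)ccc2c(OC)c(C)c(OC)c(OC)c12)(C(=O)OC)C(=O)OC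
F7 | step 12 | dimethyl 2-[(4E)-4-methyl-6-oxo-6-(5,7,8-trimethoxy-2,6-dimethylnaphthalen-1-yl)hex-4-en-1-yl]-2-[(2E)-4-oxobut-2-en-1-yl]malonate | O=C/C=C/CC(CCC/C(C)=C/C(=O)c1c(C)ccc2c(OC)c(C)c(OC)c(OC)c12)(C(=O)OC)C(=O)OC
F8 | step 16 | C11 alcohol of 23 (both C4 esters intact; C11 configuration open) | CC(C)[Si](C(C)C)(C(C)C)O[C@@H]1CC[C@H]2[C@@](C)(CCCC2(C(=O)OC)C(=O)OC)[C@@H]1C(O)c1c(C)ccc2c(OC)c(C)c(OC)c(OC)c12
F9 | step 16 | hydroxy half-acid: F8 with the equatorial C4 ester as CO2H | CC(C)[Si](C(C)C)(C(C)C)O[C@@H]1CC[C@H]2[C@@](C)(CCC[C@]2(C(=O)OC)C(=O)O)[C@@H]1C(O)c1c(C)ccc2c(OC)c(C)c(OC)c(OC)c12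
F10 | step 19 | methyl ester of 25 (C18 as CO2Me; 11,19-diol) | CC(C)[Si](C(C)C)(C(C)C)O[C@@H]1CC[C@H]2[C@@](C)(CCC[C@]2(CO)C(=O)OC)[C@@H]1C(O)c1c(C)ccc2c(OC)c(C)c(OC)c(OC)c12
F11 | step 19 | C19 iodide of F10 (axial CH2I; C11 alcohol) | CC(C)[Si](C(C)C)(C(C)C)O[C@@H]1CC[C@H]2[C@@](C)(CCC[C@]2(CI)C(=O)OC)[C@@H]1C(O)c1c(C)ccc2c(OC)c(C)c(OC)c(OC)c12
F12 | step 19 | C11 S-methyl dithiocarbonate of F11 | CC(C)[Si](C(C)C)(C(C)C)O[C@@H]1CC[C@H]2[C@@](C)(CCC[C@]2(CI)C(=O)OC)[C@@H]1C(OC(=S)SC)c1c(C)ccc2c(OC)c(C)c(OC)c(OC)c12
F13 | step 19 | methyl ester of 28 | CC(C)[Si](C(C)C)(C(C)C)O[C@@H]1CC[C@H]2[C@@](C)(CCC[C@]2(C)C(=O)OC)[C@@H]1Cc1c(C)ccc2c(OC)c(C)c(OC)c(OC)c12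
A1 | alternative 1 | 12-(tert-butyldimethylsilyloxy)-18-(tert-butyldiphenylsilyloxy)-13,14,15,16-tetranor-ent-labd-8(17)-ene | C=C1CC[C@H]2[C@@](C)(CCC[C@]2(C)CO[Si](c2ccccc2)(c2ccccc2)C(C)(C)C)[C@@H]1CCO[Si](C)(C)C(C)(C)C
A2 | alternative 1 | ring A precursor with the C9 S-methyl dithiocarbonate and the C8≡C17 alkyne (C9 configuration open) | C#CCC[C@H]1[C@@](C)(CCC[C@]1(C)CO[Si](c1ccccc1)(c1ccccc1)C(C)(C)C)C(OC(=S)SC)CCO[Si](C)(C)C(C)(C)C
A3 | alternative 2 | methyl 8,8-(ethylenedioxy)-11-(5-hydroxy-2,6-dimethylnaphthalen-1-yl)-12,13,14,15,16,17-hexanor-ent-labdan-18-oate | O1CCOC12CC[C@H]3[C@@](C)(CCC[C@]3(C)C(=O)OC)[C@@H]2Cc1c(C)ccc2c(O)c(C)ccc12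
A4 | alternative 2 | tert-butyldimethylsilyl enol ether of the corresponding 7-(decalinylmethyl)-6-methylindan-1-one | O1CCOC12CC[C@H]3[C@@](C)(CCC[C@]3(C)C(=O)OC)[C@@H]2Cc1c(C)ccc2C(O[Si](C)(C)C(C)(C)C)=CCc12
A5 | alternative 3 | 3-hydroxy-18-(tert-butyldiphenylsilyloxy)-11-(5,7,8-trimethoxy-2,6-dimethylnaphthalen-1-yl)-12,13,14,15,16-pentanor-ent-labd-8(17)-ene (3-OH equatorial) | C=C1CC[C@H]2[C@@](C)(CC[C@@H](O)[C@]2(C)CO[Si](c2ccccc2)(c2ccccc2)C(C)(C)C)[C@@H]1Cc1c(C)ccc2c(OC)c(C)c(OC)c(OC)c12
A6 | alternative 3 | (3R)-3,4-epoxide of the acyclic (5E)-alkene (8Z)-allylsilane carrying the arylmethyl group on C9 and the silyloxymethyl group on C4 | C[Si](C)(C)C/C(CC/C=C(\C)CC[C@H]1O[C@]1(C)CO[Si](c1ccccc1)(c1ccccc1)C(C)(C)C)=C\Cc1c(C)ccc2c(OC)c(C)c(OC)c(OC)c12
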